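By 2.50 min the grey flask reads electrophile at 32% of its charge, and the later readings change slowly.

| setting | grey | blue | north-west | north | west |
|---|---|---|---|---|---|
| electrophile | 0.037 M | 0.037 M | 0.037 M | 0.037 M | 0.037 M |
| nucleophile | 0.050 M | 0.10 M | 0.0630 M | 0.0370 M | 0.0480 M |
| remark | run made earlier | run made earlier |  |  |  |
| time |  |  | 40 min | 40 min | 40 min |

- grey (time / min: electrophile / %, target / %): 2.50: 32, 58; 4.00: 30, 62; 8.00: 23, 63; 15.0: 16, 59; 30.0: 12, 57
- blue (time / min: electrophile / %, target / %): 2.50: 6, 94; 8.00: 0, 97; 12.0: 0, 98; 20.0: 1, 95; 30.0: 0, 97

(each reading ± 1.5 percentage points)

- a species is counted by the electrophile in it: one self-condensation product or side product counts as two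
- what may be going on: electrophile + nucleophile -> acid set free + target; nucleophile + acid set free <-> protonated nucleophile; nucleophile <-> dormant form; 2 electrophile -> self-condensation product; electrophile + target -> side product

- part of the electrophile that has reacted at the end, north-west
- part of the electrophile that has reacted at the end, north
- part of the electrophile that has reacted at the end, west
- what raising the concentration of nucleophile from its lowest to its highest value here does to the part of the electrophile that has reacted (changes below 5 percentage points count as none) (it rises / no change / it falls)

If each electrophile reacted takes two nucleophiles, one to form target and one to trap the acid set free, nucleophile is the limiting reagent in grey. Grey should then stall with 32.4% of the electrophile left, against the first reading, and a target share of 67.6%, against a reading of 63% at 8.00 min.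

We read the slow tail as electrophile lost to target, first order in electrophile. Grey's logarithmic fall from 32% to 12% at 30.0 min, taken per minute and divided by its target share, gives the drain 0.0528 /min: a reading of the fraction of electrophile lost per minute when target equals the electrophile charged. As an estimate, we count the tail from the start. Each flask's stall remainder, decayed at the drain times its target share, gives us 97.5% reacted for north-west, 82.6% for north and 91.1% for west, so a rise.

The forecast differs: 92%, 88% and 90%, with the verdict no change, holding that “Self-condensation largely evens out conversion”.

The flasks give 96.4%, 83.9% and 89.6%. Across the range of nucleophile, it rises, by 12 percentage points.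

    electrophile + nucleophile → acid set free + target (k = 0.470 /M/s)
    nucleophile + acid set free ⇌ protonated nucleophile, settled at all times (K = 1.50 × 10⁵ /M)
    nucleophile ⇌ dormant form (K = 11.0, k = 4.80 × 10⁻⁴ /s)
    2 electrophile → self-condensation product (k = 0.00980 /M/s)
    electrophile + target → side product (k = 0.0150 /M/s)

With the drain, west's tail runs at 0.0342 /min, and we reckoned 8.90% of its electrophile left at 40 min; west holds 10%. The same rate applied to west read at 15 min leaves 21.0%. That reading shows electrophile at 20.4% and target at 56.6%.

(All runs were generated by integration with made-up constants; noise was put on by code.)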